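A direct plan would cyclodimerise the azido hydroxy acid A1 to a twofold-symmetric 26-membered diolide, cleave its two isopropenyl groups to give the diacetyl diazido diolide A2, close both six-membered rings of A2 at once by a twofold Staudinger/aza-Wittig reaction to the bis-imine A3, and then reduce one of the two imines of A3. Its weakest steps would be:
- the final reduction of one of two identical imines in A3: it can only be statistical, so unreacted, mono-reduced and doubly reduced diolide would have to be separated and recycled at the most precious stage, with unproven facial selectivity;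
- the cyclodimerisation of A1: ring size (monolide, dimer, oligomers) would be left to concentration, and a head-to-tail dimer can never tell the two halves apart;
- the carbinol of A1: it would come from an aldehyde by Grignard addition, oxidation to an enone and reagent-controlled reduction, three steps for one stereocentre, beside an azide that can add to the enone.

**Plan of the new route**
Each half is numbered as its C14 acid (C1 carboxyl, C9 = ring C6 with N, C12 = ring C3 with O, C13 = ring C2, C14 = methyl); the cuts are the two ester C–O bonds (one at a time), N1–C2 of each ring, C12–C13 of each half (acetylide + lactam carbonyl) and C7–C8 (metathesis).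
Feature used: in both rings N1–C6–C5–C4–C3(O) is the N–CH–CH2–CH2–C(=O) array of a 5-substituted pyrrolidin-2-one, and C2 with its methyl is a two-carbon unit on that carbonyl carbon; a bought lactam supplies C6 and an acetylide opens it to an ynone.
One Boc-amino alkynol serves both halves: one copy is cyclised and hydrogenated to ring B (C2 relayed from C3 and C6) before any ester exists; the other stays open, its alkyne a masked acetyl group.
Ring order: ring B, then the 26-membered diolide by two separate esterifications, then ring A in the last step by acid.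
No symmetric intermediate is made, so neither half-reduction nor cyclodimerisation occurs; C3 is set by one catalytic reduction of the ynone that the ring opening delivers, with no redox detour and no azide.

Key step: step 4

Remark: the (S,S)-configured Ru catalyst of step 5 is taken to give the (12S)-carbinol, the alkynyl group playing the part of the aryl group of aryl ketones; the (R,R)-catalyst would be used otherwise.

**Step 1**
Reactants: 1 (5S)-5-ethenylpyrrolidin-2-one; 2 methyl oct-7-enoate
Product: 3 methyl (7E)-8-[(2S)-5-oxopyrrolidin-2-yl]oct-7-enoate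
Conditions: second-generation Hoveyda–Grubbs catalyst RuCl2(H2IMes)(=CH-C6H4-2-OiPr) (5 mol %), 2 (3 equiv), 1,4-benzoquinone (10 mol %), CH2Cl2, 40 °C
Reagents that add atoms: none
Why: Olefin cross-metathesis of a terminal alkene with an allylic amide that does not homodimerise should give the E-alkene with loss of ethene, benzoquinone suppressing double-bond migration toward the C9 stereocentre.

**Step 2**
Reactants: 3 methyl (7E)-8-[(2S)-5-oxopyrrolidin-2-yl]oct-7-enoate
Product: 4 methyl 8-[(2R)-5-oxopyrrolidin-2-yl]octanoate
Conditions: H2 (1 atm), 10 % Pd/C, EtOAc, rt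
Reagents that add atoms: none
Why: Heterogeneous hydrogenation saturates the disubstituted alkene without touching C9, whose descriptor changes only because the priorities change.

**Step 3**
Reactants: 4 methyl 8-[(2R)-5-oxopyrrolidin-2-yl]octanoate
Product: 5 tert-butyl (2R)-2-(8-methoxy-8-oxooctyl)-5-oxopyrrolidine-1-carboxylate
Conditions: Boc2O, DMAP (0.2 equiv), Et3N, MeCN, rt
Reagents that add atoms: di-tert-butyl dicarbonate, CC(C)(C)OC(=O)OC(=O)OC(C)(C)C
Why: DMAP-catalysed N-acylation of the lactam gives the N-Boc lactam, whose ring carbonyl is thereby activated like that of an imide.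

**Step 4**
Reactants: 5 tert-butyl (2R)-2-(8-methoxy-8-oxooctyl)-5-oxopyrrolidine-1-carboxylate; 6 ethynyl(trimethyl)silane
Product: 7 methyl (9R)-9-[(tert-butoxycarbonyl)amino]-12-oxo-14-(trimethylsilyl)tetradec-13-ynoate
Conditions: 6, n-BuLi, THF, −78 °C; then 5, −78 °C; AcOH quench at −78 °C
Reagents that add atoms: none
Why: The lithium acetylide adds to the ring carbonyl, and the tetrahedral lithium alkoxide persists at −78 °C, so a second addition is held off and the acetic acid quench releases the open-chain ynone by C–N cleavage. The closest known reaction type is the ring opening of N-Boc pyrrolidin-2-ones and pyroglutamates by Grignard reagents and lithium acetylides to γ-(Boc-amino) ketones. No ring is closed: the five-membered lactam, which is not in the target, is cleaved at N–C12, and the new C12–C13 bond completes the C1–C14 chain of one half with nitrogen on C9 and a carbonyl on C12. No stereocentre is formed, and C9, bought with the lactam, is not α to a carbonyl and cannot epimerise. The step needs attack at the lactam carbonyl before the methyl ester and the carbamate carbonyl, and mono-addition; the first is secured by the twofold acyl activation of the ring carbonyl at −78 °C, the second by the stability of the adduct until the quench. The ynone is the substrate class on which Ru–diamine transfer hydrogenation sets a propargylic carbinol, and its alkyne is later the 6-exo-dig acceptor for ring B and the masked acetyl group of ring A.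

**Step 5**
Reactants: 7 methyl (9R)-9-[(tert-butoxycarbonyl)amino]-12-oxo-14-(trimethylsilyl)tetradec-13-ynoate
Product: 8 methyl (9R,12S)-9-[(tert-butoxycarbonyl)amino]-12-hydroxy-14-(trimethylsilyl)tetradec-13-ynoate
Conditions: Ru[(S,S)-TsNCH(Ph)CH(Ph)NH](p-cymene) (1 mol %), 2-propanol, rt
Reagents that add atoms: none
Why: Noyori asymmetric transfer hydrogenation of an α,β-acetylenic ketone should set C12 as S by catalyst control, independent of the remote C9, with ester, carbamate and silyl alkyne untouched.

**Step 6**
Reactants: 8 methyl (9R,12S)-9-[(tert-butoxycarbonyl)amino]-12-hydroxy-14-(trimethylsilyl)tetradec-13-ynoate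
Product: 9 methyl (9R,12S)-9-[(tert-butoxycarbonyl)amino]-12-hydroxytetradec-13-ynoate
Conditions: K2CO3 (0.2 equiv), MeOH, 0 °C
Reagents that add atoms: none
Why: Base-catalysed methanolysis of the C(sp)–Si bond (protodesilylation) frees the terminal alkyne, and the methyl ester can only exchange with the solvent.

**Step 7**
Reactants: 9 methyl (9R,12S)-9-[(tert-butoxycarbonyl)amino]-12-hydroxytetradec-13-ynoate
Product: 10 methyl (9R,12S)-9-amino-12-hydroxytetradec-13-ynoate
Conditions: TFA, CH2Cl2, 0 °C; then aq K2CO3
Reagents that add atoms: none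
Why: Acidolysis of the tert-butyl carbamate frees the primary amine, and the secondary propargylic alcohol does not ionise under these conditions.

**Step 8**
Reactants: 10 methyl (9R,12S)-9-amino-12-hydroxytetradec-13-ynoate
Product: 13 tert-butyl (2S,3S,6R)-3-hydroxy-6-(8-methoxy-8-oxooctyl)-2-methylpiperidine-1-carboxylate, via cyclic imine 11 (not isolated), via piperidine 12 (not isolated)
Conditions: NaAuCl4·2H2O (5 mol %), MeCN, 60 °C; evaporate; H2 (1 atm), 10 % Pd/C, MeOH, rt; then Boc2O, Et3N, rt
Reagents that add atoms: di-tert-butyl dicarbonate, CC(C)(C)OC(=O)OC(=O)OC(C)(C)C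
Why: Gold-catalysed 6-exo-dig hydroamination of the 5-alkynylamine gives the 2-methyl tetrahydropyridine 11; hydrogen should then be delivered to C2 from the ring face opposite to the C3 hydroxyl and the C6 chain, which are cis to each other, to give the all-cis (2S) piperidine 12, which Boc2O protects on nitrogen only.

**Step 9**
Reactants: 13 tert-butyl (2S,3S,6R)-3-hydroxy-6-(8-methoxy-8-oxooctyl)-2-methylpiperidine-1-carboxylate
Product: 14 8-[(2R,5S,6S)-1-(tert-butoxycarbonyl)-5-hydroxy-6-methylpiperidin-2-yl]octanoic acid
Conditions: LiOH (2 equiv), THF/MeOH/H2O, 0 °C to rt; then 1 M HCl to pH 3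
Reagents that add atoms: lithium hydroxide, [Li+].[OH-]
Why: Saponification of the methyl ester meets no base-sensitive centre and leaves the carbamate and the ring hydroxyl untouched.

**Step 10**
Reactants: 14 8-[(2R,5S,6S)-1-(tert-butoxycarbonyl)-5-hydroxy-6-methylpiperidin-2-yl]octanoic acid; 9 methyl (9R,12S)-9-[(tert-butoxycarbonyl)amino]-12-hydroxytetradec-13-ynoate
Product: 15 methyl (9R,12S)-9-[(tert-butoxycarbonyl)amino]-12-({8-[(2R,5S,6S)-1-(tert-butoxycarbonyl)-5-hydroxy-6-methylpiperidin-2-yl]octanoyl}oxy)tetradec-13-ynoate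
Conditions: 9 (1.5 equiv), DCC, DMAP (0.1 equiv), CH2Cl2, 0 °C
Reagents that add atoms: none
Why: Steglich esterification should acylate the unhindered propargylic hydroxyl of 9, used in excess, much faster than the ring hydroxyl of 14, which is flanked by the C2 methyl group on a carbamate-bearing ring; no stereocentre is touched.

**Step 11**
Reactants: 15 methyl (9R,12S)-9-[(tert-butoxycarbonyl)amino]-12-({8-[(2R,5S,6S)-1-(tert-butoxycarbonyl)-5-hydroxy-6-methylpiperidin-2-yl]octanoyl}oxy)tetradec-13-ynoate
Product: 16 (9R,12S)-9-[(tert-butoxycarbonyl)amino]-12-({8-[(2R,5S,6S)-1-(tert-butoxycarbonyl)-5-hydroxy-6-methylpiperidin-2-yl]octanoyl}oxy)tetradec-13-ynoic acid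
Conditions: Me3SnOH (5 equiv), 1,2-dichloroethane, 70 °C; then 1 M HCl wash
Reagents that add atoms: trimethyltin hydroxide, C[Sn](C)(C)O
Why: Neutral tin-hydroxide hydrolysis cleaves the unbranched methyl ester far faster than the secondary internal ester and does not touch the carbamates or the propargylic centre.

**Step 12**
Reactants: 16 (9R,12S)-9-[(tert-butoxycarbonyl)amino]-12-({8-[(2R,5S,6S)-1-(tert-butoxycarbonyl)-5-hydroxy-6-methylpiperidin-2-yl]octanoyl}oxy)tetradec-13-ynoic acid
Product: 18 alkynyl macrodiolide, via mixed anhydride 17 (not isolated)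
Conditions: 2,4,6-trichlorobenzoyl chloride, Et3N, THF, rt; then slow addition to DMAP, toluene, 80 °C (about 1 mM)
Reagents that add atoms: none
Why: Yamaguchi macrolactonisation of a seco acid that already holds both halves in order can give only the 26-membered ring, closing at the ring-B hydroxyl under high dilution with no base-sensitive centre present.

**Step 13**
Reactants: 18 alkynyl macrodiolide
Product: 19 acetyl macrodiolide
Conditions: Ph3PAuNTf2 (5 mol %), 1,4-dioxane/H2O (10:1), rt
Reagents that add atoms: water, O
Why: Gold-catalysed Markovnikov hydration with anchimeric assistance: the ester carbonyl oxygen attacks the activated alkyne in 5-exo-dig mode and water opens the acyloxonium ion to the α-acyloxy methyl ketone without breaking the C12–O bond; attack by the carbamate nitrogen instead would give an enecarbamate that step 14 converts to the same ring.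

**Step 14**
Reactants: 19 acetyl macrodiolide
Product: 21 CNP0304114.1, via amino ketone 20 (not isolated)
Conditions: TFA, CH2Cl2, 0 °C; then aq NaHCO3, rt
Reagents that add atoms: none
Why: Acidolysis removes both carbamates, and on neutralisation the primary amine of the amino ketone 20 condenses with the acetyl group of its own half in 6-exo-trig mode (intramolecular imine formation) to close ring A; the α-acyloxy ketone meets no base stronger than bicarbonate, and the hindered ring-B amine is left free.

**Compound list**

1 | (5S)-5-ethenylpyrrolidin-2-one (lactam of (S)-vigabatrin) | C=C[C@@H]1CCC(=O)N1 | starting material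
2 | methyl oct-7-enoate | C=CCCCCCC(=O)OC | starting material
3 | methyl (7E)-8-[(2S)-5-oxopyrrolidin-2-yl]oct-7-enoate | COC(=O)CCCCC/C=C/[C@@H]1CCC(=O)N1 | intermediate
4 | methyl 8-[(2R)-5-oxopyrrolidin-2-yl]octanoate | COC(=O)CCCCCCC[C@@H]1CCC(=O)N1 | intermediate
5 | tert-butyl (2R)-2-(8-methoxy-8-oxooctyl)-5-oxopyrrolidine-1-carboxylate | COC(=O)CCCCCCC[C@@H]1CCC(=O)N1C(=O)OC(C)(C)C | intermediate
6 | ethynyl(trimethyl)silane | C#C[Si](C)(C)C | starting material
7 | methyl (9R)-9-[(tert-butoxycarbonyl)amino]-12-oxo-14-(trimethylsilyl)tetradec-13-ynoate | COC(=O)CCCCCCC[C@H](CCC(=O)C#C[Si](C)(C)C)NC(=O)OC(C)(C)C | intermediate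
8 | methyl (9R,12S)-9-[(tert-butoxycarbonyl)amino]-12-hydroxy-14-(trimethylsilyl)tetradec-13-ynoate | COC(=O)CCCCCCC[C@H](CC[C@H](O)C#C[Si](C)(C)C)NC(=O)OC(C)(C)C | intermediate
9 | methyl (9R,12S)-9-[(tert-butoxycarbonyl)amino]-12-hydroxytetradec-13-ynoate | COC(=O)CCCCCCC[C@H](CC[C@H](O)C#C)NC(=O)OC(C)(C)C | intermediate
10 | methyl (9R,12S)-9-amino-12-hydroxytetradec-13-ynoate | COC(=O)CCCCCCC[C@H](CC[C@H](O)C#C)N | intermediate
11 | methyl 8-[(2R,5S)-5-hydroxy-6-methyl-2,3,4,5-tetrahydropyridin-2-yl]octanoate | CC1=N[C@@H](CC[C@@H]1O)CCCCCCCC(=O)OC | intermediate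
12 | methyl 8-[(2R,5S,6S)-5-hydroxy-6-methylpiperidin-2-yl]octanoate | O[C@H]1CC[C@@H](CCCCCCCC(=O)OC)N[C@H]1C | intermediate
13 | tert-butyl (2S,3S,6R)-3-hydroxy-6-(8-methoxy-8-oxooctyl)-2-methylpiperidine-1-carboxylate | O[C@H]1CC[C@@H](CCCCCCCC(=O)OC)N(C(=O)OC(C)(C)C)[C@H]1C | intermediate
14 | 8-[(2R,5S,6S)-1-(tert-butoxycarbonyl)-5-hydroxy-6-methylpiperidin-2-yl]octanoic acid | O[C@H]1CC[C@@H](CCCCCCCC(=O)O)N(C(=O)OC(C)(C)C)[C@H]1C | intermediate
15 | methyl (9R,12S)-9-[(tert-butoxycarbonyl)amino]-12-({8-[(2R,5S,6S)-1-(tert-butoxycarbonyl)-5-hydroxy-6-methylpiperidin-2-yl]octanoyl}oxy)tetradec-13-ynoate | COC(=O)CCCCCCC[C@H](CC[C@H](OC(=O)CCCCCCC[C@@H]1CC[C@H](O)[C@H](C)N1C(=O)OC(C)(C)C)C#C)NC(=O)OC(C)(C)C | intermediate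
16 | (9R,12S)-9-[(tert-butoxycarbonyl)amino]-12-({8-[(2R,5S,6S)-1-(tert-butoxycarbonyl)-5-hydroxy-6-methylpiperidin-2-yl]octanoyl}oxy)tetradec-13-ynoic acid | OC(=O)CCCCCCC[C@H](CC[C@H](OC(=O)CCCCCCC[C@@H]1CC[C@H](O)[C@H](C)N1C(=O)OC(C)(C)C)C#C)NC(=O)OC(C)(C)C | intermediate
17 | mixed anhydride of 16 and 2,4,6-trichlorobenzoic acid | O=C(OC(=O)c1c(Cl)cc(Cl)cc1Cl)CCCCCCC[C@H](CC[C@H](OC(=O)CCCCCCC[C@@H]2CC[C@H](O)[C@H](C)N2C(=O)OC(C)(C)C)C#C)NC(=O)OC(C)(C)C | intermediate
18 | alkynyl macrodiolide: 26-membered diolide, ring B as N-Boc (2S,3S,6R)-2-methylpiperidine (ester oxygen on C3, chain on C6), other half open with (R)-CH(NHBoc) and (S)-CH(C≡CH)–O | O=C1CCCCCCC[C@@H](NC(=O)OC(C)(C)C)CC[C@@H](C#C)OC(=O)CCCCCCC[C@@H]2CC[C@H](O1)[C@H](C)N2C(=O)OC(C)(C)C | intermediate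
19 | acetyl macrodiolide: as 18 with the (S)-carbinol carbon bearing acetyl in place of ethynyl | O=C1CCCCCCC[C@@H](NC(=O)OC(C)(C)C)CC[C@@H](C(C)=O)OC(=O)CCCCCCC[C@@H]2CC[C@H](O1)[C@H](C)N2C(=O)OC(C)(C)C | intermediate
20 | amino ketone: 19 without both Boc groups (ring-B piperidine NH, open half with (R)-CH(NH2) and (S)-CH(acetyl)–O ester carbon) | O=C1CCCCCCC[C@@H](N)CC[C@@H](C(C)=O)OC(=O)CCCCCCC[C@@H]2CC[C@H](O1)[C@H](C)N2 | intermediate
21 | CNP0304114.1: ring A (3S,6R)-2-methyl-3,4,5,6-tetrahydropyridine, ring B all-cis (2S,3S,6R)-2-methylpiperidine, joined by the two ester chains | CC1=N[C@@H]2CCCCCCCC(=O)O[C@H]3CC[C@@H](CCCCCCCC(=O)O[C@H]1CC2)N[C@H]3C | target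

**Step count and risks**

Total: 14 steps. Longest linear sequence: 14 steps (compound 9 enters twice, in steps 7 and 10).

Steps most likely to fail:

1. Step 13 (gold-catalysed hydration on the macrodiolide). The propargylic ester could undergo acyloxy migration or ionisation on gold instead of hydration, enlarging or opening the diolide, or a carbamate could be lost early. The fallback leaves the alkyne alone until the nitrogen is free. From 18, TFA in CH2Cl2 would remove both carbamates to give the bis-deprotected alkynyl macrodiolide F1. NaAuCl4·2H2O (or AgOTf) in MeCN would then close ring A by the same 6-exo-dig hydroamination of a 5-alkynylamine as in step 8, without hydrogen, and return to the route at 21.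

2. Step 10 (chemoselective esterification). The two secondary hydroxyl groups might not be told apart well enough, so that the hydroxy acid 14 esterifies itself to oligomers or a cyclodimer. The fallback makes the two ester bonds in the reverse order, so that each partner has a single free function. From 9, TBSCl/imidazole would give methyl (9R,12S)-9-[(tert-butoxycarbonyl)amino]-12-[(tert-butyldimethylsilyl)oxy]tetradec-13-ynoate F2, and LiOH its acid F3. Yamaguchi esterification of F3 with the only hydroxyl of 13 would give the diester F4. HF·pyridine would give the propargylic alcohol F5, and Me3SnOH, now beside a hindered ring ester, the seco acid F6. Macrolactonisation of F6 at the unhindered propargylic hydroxyl would return to the route at 18.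

3. Step 8 (hydroamination and hydrogenation). The α-hydroxy imine 11 could tautomerise to an α-amino ketone before it is reduced, with loss of the C3 centre, or hydrogen could add to the wrong face. The fallback closes the ring on a ketone under acid. From 9, hydration of the alkyne (Ph3PAuNTf2 in wet dioxane, or Hg(OTf)2) would give the α-hydroxy methyl ketone F7. TFA followed at once by H2 over Pd/C in methanol would reduce the protonated form of 11 as it forms (intramolecular reductive amination) to the piperidine 12, and Boc2O would return to the route at 13.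

**Further compounds**

F1 | step 13 | bis-deprotected alkynyl macrodiolide (18 without both Boc groups) | O=C1CCCCCCC[C@@H](N)CC[C@@H](C#C)OC(=O)CCCCCCC[C@@H]2CC[C@H](O1)[C@H](C)N2
F2 | step 10 | methyl (9R,12S)-9-[(tert-butoxycarbonyl)amino]-12-[(tert-butyldimethylsilyl)oxy]tetradec-13-ynoate | COC(=O)CCCCCCC[C@H](CC[C@H](O[Si](C)(C)C(C)(C)C)C#C)NC(=O)OC(C)(C)C
F3 | step 10 | (9R,12S)-9-[(tert-butoxycarbonyl)amino]-12-[(tert-butyldimethylsilyl)oxy]tetradec-13-ynoic acid | OC(=O)CCCCCCC[C@H](CC[C@H](O[Si](C)(C)C(C)(C)C)C#C)NC(=O)OC(C)(C)C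
F4 | step 10 | ester of F3 with the ring hydroxyl of 13 | COC(=O)CCCCCCC[C@@H]1CC[C@H](OC(=O)CCCCCCC[C@H](CC[C@H](O[Si](C)(C)C(C)(C)C)C#C)NC(=O)OC(C)(C)C)[C@H](C)N1C(=O)OC(C)(C)C
F5 | step 10 | desilylated F4 (free propargylic alcohol, methyl ester) | COC(=O)CCCCCCC[C@@H]1CC[C@H](OC(=O)CCCCCCC[C@H](CC[C@H](O)C#C)NC(=O)OC(C)(C)C)[C@H](C)N1C(=O)OC(C)(C)C
F6 | step 10 | seco acid from F5 (free propargylic alcohol, free ring-B chain acid) | OC(=O)CCCCCCC[C@@H]1CC[C@H](OC(=O)CCCCCCC[C@H](CC[C@H](O)C#C)NC(=O)OC(C)(C)C)[C@H](C)N1C(=O)OC(C)(C)C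
F7 | step 8 | methyl (9R,12S)-9-[(tert-butoxycarbonyl)amino]-12-hydroxy-13-oxotetradecanoate | COC(=O)CCCCCCC[C@H](CC[C@H](O)C(C)=O)NC(=O)OC(C)(C)C
A1 | direct plan | (9R,12S)-9-azido-12-hydroxy-13-methyltetradec-13-enoic acid | C=C(C)[C@@H](O)CC[C@H](N=[N+]=[N-])CCCCCCCC(=O)O
A2 | direct plan | (10R,13S,23R,26S)-13,26-diacetyl-10,23-diazido-1,14-dioxacyclohexacosane-2,15-dione | O1[C@H](C(C)=O)CC[C@H](N=[N+]=[N-])CCCCCCCC(=O)O[C@H](C(C)=O)CC[C@H](N=[N+]=[N-])CCCCCCCC1=O
A3 | direct plan | bis-imine diolide (both halves (3S,6R)-2-methyl-3,4,5,6-tetrahydropyridine) | CC1=N[C@@H]2CCCCCCCC(=O)O[C@H]3CC[C@@H](CCCCCCCC(=O)O[C@H]1CC2)N=C3C
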